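**Retrosynthetic overview**
- The ester is attached last to the secondary OH of an anti-1,2-diol, which comes from peripheral epoxidation of an (E)-trisubstituted ring alkene and inverting hydrolysis at the tertiary carbon.
- The α-methylene-γ-lactone (last ring formed) comes from Pd-catalysed CO insertion into a trans-homopropargylic alcohol.
- The ten-membered ring comes from anionic oxy-Cope ring expansion of a 1,2-dialkenylcyclohexanol; one quaternary carbon is sacrificed to set both lactone stereocentres.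
- The dialkenylcyclohexanol comes from diynide addition and hydroalumination on a 2-(silyloxyvinyl)-2,6-dimethylcyclohexanone, itself from a 2-allyl ketone.
- The allyl ketone comes from chiral-lithium-amide desymmetrisation and allylation of meso cis-2,6-dimethylcyclohexanone (six-membered ring, formed first by hydrogenation of 2,6-dimethylphenol).

Assumption: lithium (S,S)-bis(1-phenylethyl)amide is taken to remove the proton at the (R)-α-carbon of the meso ketone (by analogy with its sense on 4-tert-butylcyclohexanone); if the sense is opposite, the (R,R)-amide is used.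

**Step 1**
Reactants: 1 2,6-dimethylphenol
Product: 2 cis-2,6-dimethylcyclohexan-1-one (meso; 2R,6S)
Conditions: H2 (10 bar), 5% Pd/C, cyclohexane, 120 °C; then NaOMe (cat.), MeOH, rt; fractional distillation (cis ≥ 97%)
Reagents that add atoms: none
Why: Heterogeneous Pd-catalysed arene hydrogenation stops at the ketone because the intermediate enol tautomerises and desorbs, and base equilibration of the two α-centres favours the diequatorial cis (meso) isomer, so no chirality is introduced yet.

**Step 2**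
Reactants: 2 cis-2,6-dimethylcyclohexan-1-one; 3 allyl bromide (3-bromoprop-1-ene)
Product: 5 (2R,6S)-2,6-dimethyl-2-(prop-2-en-1-yl)cyclohexan-1-one, via lithium enolate 4 (not isolated)
Conditions: (S,S)-bis(1-phenylethyl)amine (1.1 equiv), n-BuLi (1.1 equiv), LiCl (0.5 equiv), THF, −78 °C, slow addition of 2; then 3 (3 equiv), DMPU, −78 → −20 °C
Reagents that add atoms: allyl bromide 3 (C=CCBr)
Why: Key step: enantiotopos-selective deprotonation of the meso ketone by the chiral lithium amide (Simpkins-type desymmetrisation, external quench with LiCl) leaves the (S)-α-centre, and C-allylation of the tetrasubstituted enolate occurs anti to the C6 methyl (pseudo-axial to avoid allylic strain with O–Li), giving the (2R) quaternary centre with the two methyls cis.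

**Step 3**
Reactants: 5 (2R,6S)-2,6-dimethyl-2-(prop-2-en-1-yl)cyclohexan-1-one
Product: 7 2-[(1R,3S)-1,3-dimethyl-2-oxocyclohexyl]acetaldehyde, via ozonide 6 (not isolated)
Conditions: O3, CH2Cl2, −78 °C; then PPh3, −78 °C → rt
Reagents that add atoms: ozone ([O-][O+]=O)
Why: Ozonolysis (Criegee mechanism) cleaves only the terminal alkene and the phosphine reduces the ozonide under neutral conditions, so neither stereocentre is touched.

**Step 4**
Reactants: 7 2-[(1R,3S)-1,3-dimethyl-2-oxocyclohexyl]acetaldehyde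
Product: 8 (2R,6S)-2,6-dimethyl-2-[(E)-2-{[tri(propan-2-yl)silyl]oxy}ethenyl]cyclohexan-1-one
Conditions: i-Pr3SiOTf (1.05 equiv), Et3N (2 equiv), CH2Cl2, −78 → 0 °C
Reagents that add atoms: triisopropylsilyl trifluoromethanesulfonate (CC(C)[Si](C(C)C)(C(C)C)OS(=O)(=O)C(F)(F)F)
Why: Soft enolisation (silyl triflate/amine) occurs at the unhindered aldehyde CH2 rather than the hindered ketone, and the enol ether is expected to form E because the Z isomer would place the silyloxy group cis to the quaternary ring carbon.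

**Step 5**
Reactants: 8 (2R,6S)-2,6-dimethyl-2-[(E)-2-{[tri(propan-2-yl)silyl]oxy}ethenyl]cyclohexan-1-one; 9 1,4-bis(trimethylsilyl)buta-1,3-diyne
Product: 12 (1S,2R,6S)-2,6-dimethyl-2-[(E)-2-{[tri(propan-2-yl)silyl]oxy}ethenyl]-1-[(E)-4-(trimethylsilyl)but-1-en-3-yn-1-yl]cyclohexan-1-ol, via lithium diynide 10 (not isolated), via lithium alkoxide 11 (not isolated)
Conditions: 9, MeLi·LiBr (1.0 equiv), THF, −78 °C → rt; 8, −78 → 0 °C; then NaAlH2(OCH2CH2OCH3)2 (2.5 equiv), 0 °C → rt; aq. KNaC4H4O6
Reagents that add atoms: 1,4-bis(trimethylsilyl)buta-1,3-diyne 9 (C[Si](C)(C)C#CC#C[Si](C)(C)C)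
Why: Mono-desilylation of 9 gives a weakly basic lithium diynide that adds 1,2 to the hindered ketone (axial attack, trans to the silyloxyvinyl group; either carbinol epimer is usable because this centre is lost later), and the alkoxide then directs trans-hydroalumination of the proximal triple bond to the (E)-enyne.

**Step 6**
Reactants: 12 (1S,2R,6S)-2,6-dimethyl-2-[(E)-2-{[tri(propan-2-yl)silyl]oxy}ethenyl]-1-[(E)-4-(trimethylsilyl)but-1-en-3-yn-1-yl]cyclohexan-1-ol
Product: 16 (3R,4S,5E,10S)-3-ethynyl-4-hydroxy-6,10-dimethylcyclodec-5-en-1-one, via potassium alkoxide 13 (not isolated), via potassium enolate 14 (not isolated), via bis-silyl ketone 15 (not isolated)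
Conditions: KH (2 equiv), 18-crown-6 (2 equiv), THF, 0 → 40 °C; AcOH (4 equiv), −78 °C; then Bu4NF (3 equiv), THF, rt
Reagents that add atoms: none
Why: Anionic oxy-Cope rearrangement ([3,3]-sigmatropic, Evans–Golob type) through a chair transition state with alkynyl and silyloxy groups both equatorial expands the six-membered ring to the (E)-cyclodecenone and transfers the chirality of the quaternary carbon to the two new centres (3R,4S, as the trans-lactone needs) with the C10 methyl centre a spectator, after which cold AcOH protonates the enolate and fluoride removes both silyl groups.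

**Step 7**
Reactants: 16 (3R,4S,5E,10S)-3-ethynyl-4-hydroxy-6,10-dimethylcyclodec-5-en-1-one
Product: 17 (3aR,6S,10E,11aS)-6,10-dimethyl-3-methylidene-3a,4,6,7,8,9-hexahydrocyclodeca[b]furan-2,5(3H,11aH)-dione
Conditions: CO (8 atm), PdCl2 (5 mol%), SnCl2 (5 mol%), PPh3 (10 mol%), MeCN, 75 °C
Reagents that add atoms: carbon monoxide ([C-]#[O+])
Why: Norton-type palladium-catalysed cyclocarbonylation, in which an alkoxycarbonyl–palladium species from the homopropargylic hydroxyl and CO adds syn across the terminal alkyne and protonolysis releases the α-methylene-γ-butyrolactone, the trans ring fusion being fixed by the centres set in step 6.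

**Step 8**
Reactants: 17 (3aR,6S,10E,11aS)-6,10-dimethyl-3-methylidene-3a,4,6,7,8,9-hexahydrocyclodeca[b]furan-2,5(3H,11aH)-dione
Product: 19 (3aR,6S,10R,11S,11aR)-10,11-dihydroxy-6,10-dimethyl-3-methylidene-3a,4,6,7,8,9,10,11-octahydrocyclodeca[b]furan-2,5(3H,11aH)-dione, via epoxide 18 (not isolated)
Conditions: dimethyldioxirane (1.1 equiv), acetone, −20 → 0 °C; evaporate; then HClO4 (10 mol%), THF/H2O 3:1, 0 °C
Reagents that add atoms: dimethyldioxirane (CC1(C)OO1); water (O)
Why: Dioxirane epoxidation (Prilezhaev type) attacks the peripheral face of the electron-rich (E)-trisubstituted ring alkene, the face of the allylic C–O bond once allylic 1,3-strain holds H-11a in the alkene plane (the parthenolide sense), giving the (10S,11S)-epoxide, and acid-catalysed anti opening at the tertiary carbon (by water, or by the transannular ketone oxygen followed by hemiketal hydrolysis) inverts C10 to R while C11 keeps its oxygen as the (S)-alcohol.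

**Step 9**
Reactants: 19 the 10,11-diol; 20 (2S)-2-methylbutanoic acid
Product: 21 (3aR,6S,10R,11S,11aR)-10-hydroxy-6,10-dimethyl-3-methylidene-2,5-dioxododecahydrocyclodeca[b]furan-11-yl (2S)-2-methylbutanoate (target)
Conditions: 20 (1.5 equiv), N,N'-diisopropylcarbodiimide (1.5 equiv), 4-(dimethylamino)pyridine (0.2 equiv), CH2Cl2, 0 °C → rt
Reagents that add atoms: (2S)-2-methylbutanoic acid 20 (CC[C@H](C)C(=O)O)
Why: Steglich esterification acylates the secondary hydroxyl selectively over the tertiary one, and the α-stereocentre of the chiral-pool acid is not enolised under these mild carbodiimide conditions.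

**Compound list**
1 | 2,6-dimethylphenol | Cc1cccc(C)c1O | starting material
2 | cis-2,6-dimethylcyclohexan-1-one (meso; 2R,6S) | O=C1[C@@H](C)CCC[C@H]1C | intermediate
3 | allyl bromide (3-bromoprop-1-ene) | C=CCBr | starting material
4 | lithium (6S)-2,6-dimethylcyclohex-1-en-1-olate | [Li+].[O-]C1=C(C)CCC[C@@H]1C | intermediate
5 | (2R,6S)-2,6-dimethyl-2-(prop-2-en-1-yl)cyclohexan-1-one | O=C1[C@@H](C)CCC[C@]1(C)CC=C | intermediate
6 | (2R,6S)-2,6-dimethyl-2-[(1,2,4-trioxolan-3-yl)methyl]cyclohexan-1-one (ozonide, epimer mixture at the trioxolane carbon) | O=C1[C@@H](C)CCC[C@]1(C)CC1OCOO1 | intermediate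
7 | 2-[(1R,3S)-1,3-dimethyl-2-oxocyclohexyl]acetaldehyde | O=C1[C@@H](C)CCC[C@]1(C)CC=O | intermediate
8 | (2R,6S)-2,6-dimethyl-2-[(E)-2-{[tri(propan-2-yl)silyl]oxy}ethenyl]cyclohexan-1-one | O=C1[C@@H](C)CCC[C@]1(C)/C=C/O[Si](C(C)C)(C(C)C)C(C)C | intermediate
9 | 1,4-bis(trimethylsilyl)buta-1,3-diyne | C[Si](C)(C)C#CC#C[Si](C)(C)C | starting material
10 | lithium 4-(trimethylsilyl)buta-1,3-diyn-1-ide | [Li+].[C-]#CC#C[Si](C)(C)C | intermediate
11 | lithium (1R,2R,6S)-2,6-dimethyl-2-[(E)-2-{[tri(propan-2-yl)silyl]oxy}ethenyl]-1-[4-(trimethylsilyl)buta-1,3-diyn-1-yl]cyclohexan-1-olate | [Li+].[O-][C@]1(C#CC#C[Si](C)(C)C)[C@@H](C)CCC[C@]1(C)/C=C/O[Si](C(C)C)(C(C)C)C(C)C | intermediate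
12 | (1S,2R,6S)-2,6-dimethyl-2-[(E)-2-{[tri(propan-2-yl)silyl]oxy}ethenyl]-1-[(E)-4-(trimethylsilyl)but-1-en-3-yn-1-yl]cyclohexan-1-ol | O[C@]1(/C=C/C#C[Si](C)(C)C)[C@@H](C)CCC[C@]1(C)/C=C/O[Si](C(C)C)(C(C)C)C(C)C | intermediate
13 | potassium alkoxide of 12 | [K+].[O-][C@]1(/C=C/C#C[Si](C)(C)C)[C@@H](C)CCC[C@]1(C)/C=C/O[Si](C(C)C)(C(C)C)C(C)C | intermediate
14 | potassium (1Z,3R,4S,5E,10S)-6,10-dimethyl-4-{[tri(propan-2-yl)silyl]oxy}-3-[(trimethylsilyl)ethynyl]cyclodeca-1,5-dien-1-olate (enolate geometry shown for the major chair; it has no consequence) | [K+].C[Si](C)(C)C#C[C@H]1/C=C(\[O-])[C@@H](C)CCC/C(C)=C/[C@@H]1O[Si](C(C)C)(C(C)C)C(C)C | intermediate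
15 | (3R,4S,5E,10S)-6,10-dimethyl-4-{[tri(propan-2-yl)silyl]oxy}-3-[(trimethylsilyl)ethynyl]cyclodec-5-en-1-one | C[Si](C)(C)C#C[C@H]1CC(=O)[C@@H](C)CCC/C(C)=C/[C@@H]1O[Si](C(C)C)(C(C)C)C(C)C | intermediate
16 | (3R,4S,5E,10S)-3-ethynyl-4-hydroxy-6,10-dimethylcyclodec-5-en-1-one | C#C[C@H]1CC(=O)[C@@H](C)CCC/C(C)=C/[C@@H]1O | intermediate
17 | (3aR,6S,10E,11aS)-6,10-dimethyl-3-methylidene-3a,4,6,7,8,9-hexahydrocyclodeca[b]furan-2,5(3H,11aH)-dione | C=C1C(=O)O[C@H]2/C=C(\C)CCC[C@H](C)C(=O)C[C@H]12 | intermediate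
18 | (3aR,6S,10S,11S,11aR)-10,11-epoxy-6,10-dimethyl-3-methylidene-3a,4,6,7,8,9,10,11-octahydrocyclodeca[b]furan-2,5(3H,11aH)-dione | C=C1C(=O)O[C@@H]2[C@@H]1CC(=O)[C@@H](C)CCC[C@]3(C)O[C@@H]23 | intermediate
19 | (3aR,6S,10R,11S,11aR)-10,11-dihydroxy-6,10-dimethyl-3-methylidene-3a,4,6,7,8,9,10,11-octahydrocyclodeca[b]furan-2,5(3H,11aH)-dione | C=C1C(=O)O[C@@H]2[C@@H]1CC(=O)[C@@H](C)CCC[C@@](C)(O)[C@H]2O | intermediate
20 | (2S)-2-methylbutanoic acid | CC[C@H](C)C(=O)O | starting material
21 | (3aR,6S,10R,11S,11aR)-10-hydroxy-6,10-dimethyl-3-methylidene-2,5-dioxododecahydrocyclodeca[b]furan-11-yl (2S)-2-methylbutanoate | C=C1C(=O)O[C@@H]2[C@@H]1CC(=O)[C@@H](C)CCC[C@@](C)(O)[C@H]2OC(=O)[C@@H](C)CC | target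

**Step count and risks**
Total step count: 9. Longest linear sequence: 9 steps (1 → 21); compounds 3, 9 and 20 are bought.

Three steps most likely to fail:

Step 2 (enantiomeric excess of the external-quench deprotonation and the cis/trans ratio of the allylation). The fallback sets out from 2 and returns at 5. Ketone 2 is converted with LiN(SiMe3)2 and allyl chloroformate into allyl 2,6-dimethylcyclohex-1-en-1-yl carbonate F1. Decarboxylative asymmetric allylic alkylation with Pd2(dba)3 and (R)-t-Bu-PHOX then sets the quaternary centre (2R) under catalyst control. It gives 5 together with its C6 epimer (2R,6R)-2,6-dimethyl-2-(prop-2-en-1-yl)cyclohexan-1-one F2. The two are separated and F2 is recycled by NaOMe equilibration of its enolisable C6 centre, so the material converges on 5.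

Step 7 (cyclocarbonylation of a hindered alcohol that can form a hemiketal with the ring ketone and dehydrate). The fallback sets out from 16 and returns at 17. Markovnikov stannylcupration of the terminal alkyne with Me3SnCu·SMe2 and MeOH gives (3S,4S,5E,10S)-4-hydroxy-6,10-dimethyl-3-[1-(trimethylstannyl)ethenyl]cyclodec-5-en-1-one F3. Iododestannylation with I2 gives (3S,4S,5E,10S)-4-hydroxy-3-(1-iodoethenyl)-6,10-dimethylcyclodec-5-en-1-one F4. Carbonylative lactonisation of this vinyl iodide with Pd(PPh3)4, CO (1 atm) and Et3N closes the α-methylene lactone 17.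

Step 8 (backside opening at the tertiary carbon must come from the ring interior, and transannular side reactions or the wrong regiochemistry are possible). The fallback sets out from 17 and returns at 21 without passing through 19. Reagent-controlled epoxidation with the D-fructose-derived Shi ketone and KHSO5 is aimed at the other alkene face, giving (3aR,6S,10R,11R,11aR)-10,11-epoxy-6,10-dimethyl-3-methylidene-3a,4,6,7,8,9,10,11-octahydrocyclodeca[b]furan-2,5(3H,11aH)-dione F5. This epoxide is opened at the secondary carbon by cesium (2S)-2-methylbutanoate (from 20 and Cs2CO3; 18-crown-6, toluene, 80 °C), with inversion at C11 and retention at C10. The ester is installed directly and the product is 21.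

**Further compounds**
F1 | step 2 | allyl 2,6-dimethylcyclohex-1-en-1-yl carbonate (racemic) | C=CCOC(=O)OC1=C(C)CCCC1C
F2 | step 2 | (2R,6R)-2,6-dimethyl-2-(prop-2-en-1-yl)cyclohexan-1-one | O=C1[C@H](C)CCC[C@]1(C)CC=C
F3 | step 7 | (3S,4S,5E,10S)-4-hydroxy-6,10-dimethyl-3-[1-(trimethylstannyl)ethenyl]cyclodec-5-en-1-one | C=C([Sn](C)(C)C)[C@H]1CC(=O)[C@@H](C)CCC/C(C)=C/[C@@H]1O
F4 | step 7 | (3S,4S,5E,10S)-4-hydroxy-3-(1-iodoethenyl)-6,10-dimethylcyclodec-5-en-1-one | C=C(I)[C@H]1CC(=O)[C@@H](C)CCC/C(C)=C/[C@@H]1O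
F5 | step 8 | (3aR,6S,10R,11R,11aR)-10,11-epoxy-6,10-dimethyl-3-methylidene-3a,4,6,7,8,9,10,11-octahydrocyclodeca[b]furan-2,5(3H,11aH)-dione | C=C1C(=O)O[C@@H]2[C@@H]1CC(=O)[C@@H](C)CCC[C@@]3(C)O[C@H]23
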